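## Structural features

3-O-Acetylpadmatin is a 2,3-trans-dihydroflavonol: a chroman-4-one in which benzo ring A is fused to the oxygen heterocycle ring C, with a catechol ring B on C2 and an acetoxy group on C3. C2 and C3 are adjacent stereocentres, both R, and the C2 aryl and C3 acetoxy groups are trans (both equatorial on the half-chair of ring C). Ring A is a phloroglucinol unit with three different oxygens: O1 belongs to ring C, O5 is a free hydroxyl hydrogen-bonded to the C4 carbonyl, and O7 is a methyl ether. The fragile points are the acetate beside the ketone (lost to base and nucleophiles), the enolisable C3–H, the air-sensitive catechol, and the C2–O1 bond. That bond is a benzylic aryl ether β to the carbonyl: base opens ring C to a chalcone by retro-oxa-Michael reaction and acid can ionise it, and either event erases C2. The carbon skeleton is simple; the real difficulty is to set C2 absolutely, to place the C3 oxygen trans to the aryl group, and to finish with three free phenols while one aryl methyl ether and the acetate survive. The key step exploits the fact that C2 is a benzylic ether carbon, bound to O1 and ring B, lying 1,6 to C3 along the chain C3–C4–C4a–C8a–O1–C2. A carbenoid at C3, next to the C4 ketone, can therefore insert into a C2–H bond, forming C2–C3, closing ring C and creating C2 under catalyst control.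

## Logic of the disconnections

**11 ⇒ 10.** The O–CH2 bonds at O3', O4' and O5 are cut last; the two benzyl ethers inside the O5 group fall in the same operation. The free catechol and the chelated phenol would not survive a carbenoid, a silyl triflate or an acylating agent, so they stay masked to the end. Because every mask is a benzylic ether, one hydrogenolysis replaces a Lewis-acid cleavage of a C5 methyl ether next to an acetate and a second methyl ether. The demand is that hydrogenolysis spares the acetate, the ketone and the ring C2–O1 bond.

**10 ⇒ 9.** The acetyl–O3 bond is cut. In 9 the C3 hydroxyl is the only free OH, so the acetylation has no selectivity problem. The demand is a base mild enough not to enolise C3 or open ring C.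

**9 ⇒ 7 ⇒ 6.** The C3–O bond is cut and traced to the enol ether 7 of ketone 6. This removes one stereocentre and leaves C2 as the only control element. The forward step must deliver oxygen to the face of C3 opposite the C2 aryl group, and the enol ether must be made without a free enolate or a long-lived cation that would scramble C2.

**6 ⇒ 5.** The C2–C3 bond is cut; this is the key disconnection. It removes ring C and the C2 stereocentre and leaves an achiral diazomethyl ketone with two identical arylmethyl ethers flanking the acyl group. The forward step must prefer C–H insertion to attack on an ether oxygen and must distinguish the two enantiotopic benzylic hydrogens. The precursor is redesigned in one respect relative to the simplest version, in which O5 would be a methyl ether: O5 carries a second copy of the 3,4-bis(benzyloxy)benzyl group. The two flanks are then homotopic, insertion on either side gives the same product, and the O5 group is removable together with the benzyl ethers. A plain benzyl ether at O5 would offer a second, different benzylic C–H site and is avoided.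

**5 ⇒ 4 ⇒ 3.** The C3–N bond is cut and traced through the trifluoroacetyl-activated diketone 4 to methyl ketone 3. Starting at the ketone oxidation level avoids an aldehyde-to-acid oxidation, an acid chloride (HCl beside acid-labile, electron-rich benzyl ethers) and a toxic silylated diazomethane. The demand is clean kinetic enolisation of the methyl group and a base-mediated diazo transfer.

**3 ⇒ 1 + 2.** The two aryl O–CH2 bonds are cut, giving a symmetric dihydroxy ketone and two equivalents of one benzylic chloride. No regiochemical choice arises. The demand is O- rather than C-alkylation, including at the second, hydrogen-bonded hydroxyl.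

## Other disconnections considered

**Alternative 1:** ring A is built last by cutting C8–C8a and C4a–C5.
- **Forward step.** A Diels–Alder reaction of the ketene acetal diene 1,3-dimethoxy-1-(trimethylsilyloxy)buta-1,3-diene A3 with (2R,3R)-2-[3,4-bis(benzyloxy)phenyl]-4-oxo-5-(phenylsulfinyl)-3,4-dihydro-2H-pyran-3-yl acetate A2. The CH2 terminus of A3 bonds to the β-carbon (future C8a) and the acetal carbon to the sulfinyl-bearing α-carbon (future C4a). Loss of benzenesulfenic acid and methanol then aromatises ring A to 3',4'-di-O-benzyl-3-O-acetylpadmatin A1.
- **In its favour.** The two different oxygens of A3 map directly onto the free C5 hydroxyl and the C7 methyl ether, so no group is needed on O5. Both stereocentres and the acetate are already present, and A1 is one hydrogenolysis from the target. On steps after the key step it is the better plan (one against four). Its regiochemistry follows from substrate polarity and is probably more predictable than the chemoselectivity of a carbenoid.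
- **Against it here.** A2 is a vinylogous ester and a reluctant dienophile. Its α-acetoxy ketone has to survive the cycloaddition and the two eliminations without epimerising C3 or losing acetic acid to a 4-pyranone. Above all, A2 must first be made enantiopure with both stereocentres in a small heterocycle and then sulfenylated and oxidised.
- **Comparison.** The alternative spends its main effort on a phloroglucinol ring that can be bought, and in total steps it should be clearly longer. The chosen plan builds only ring C and the stereocentres on a purchased ring A, at the price of a less predictable key step.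

**Alternative 2:** three bonds are cut, C4a–C4, C4–C3 and O1–C2.
- **Forward step.** 3-(Benzyloxy)-2-iodo-5-methoxyphenol A5, carbon monoxide and 1,2-bis(benzyloxy)-4-ethynylbenzene A6 are coupled with PdCl2(PPh3)2 in diethylamine. Zerovalent palladium adds to the C–I bond, CO inserts, the acyl palladium couples with the alkyne to an ynone, and the phenoxide closes ring C by conjugate addition to give 5-(benzyloxy)-2-[3,4-bis(benzyloxy)phenyl]-7-methoxy-4H-chromen-4-one A4.
- **In its favour.** It is the most convergent plan: two simple halves and CO give the whole C–O skeleton in one operation. On skeletal step economy it is better than the chosen plan. A benzyl ether on O5 is harmless in this chemistry, so the all-hydrogenolysis end game is equally available.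
- **Against it here.** A4 is flat, so neither C2 nor C3 is set. The C2=C3 bond of an electron-rich, 5,7-dioxygenated flavone would have to be reduced enantioselectively, and C3 would then be oxidised by the same enol ether sequence used here. Five-membered closure to an aurone can compete, CO gas is needed, and A5 requires a regioselective iodination between two oxygens.
- **Comparison.** The alternative solves the easy part (the skeleton) very well and postpones the hard part (the stereocentres). The chosen key step forms one bond fewer but sets C2, which then controls C3. After an asymmetric reduction the alternative would stand where compound 6 stands, without a clear saving in steps.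

**Alternative 3:** the aryl ether bond O1–C8a is cut.
- **Forward step.** The anti-aldol (2R,3R)-2-(allyloxy)-3-[3,4-bis(benzyloxy)phenyl]-1-(2-fluoro-4,6-dimethoxyphenyl)-3-hydroxypropan-1-one A8 is made from 2-(allyloxy)-1-(2-fluoro-4,6-dimethoxyphenyl)ethanone A9 and 3,4-bis(benzyloxy)benzaldehyde A10. K2CO3 then makes the alkoxide, which displaces the ortho fluoride by SNAr to give 3-O-allyl-3',4'-di-O-benzyl-5-O-methylpadmatin A7. Neither stereocentre takes part in the ring closure.
- **In its favour.** Both stereocentres come from one aldol step, and the same C2–C3 bond is made convergently from two halves of similar size. The ring closure needs no transition metal and is activated by the ortho acyl group, with both methoxy groups meta to the fluoride. On stereochemical economy it is the equal or the better of the chosen plan if the aldol is selective, and its step count is about the same.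
- **Against it here.** An enantio- and anti-selective aldol of an α-alkoxy aryl ketone with an electron-rich, reversible aromatic aldehyde is itself an open problem of control. Under K2CO3 the β-hydroxy ketone can undergo retro-aldol cleavage or dehydration to a chalcone before it cyclises. A7 still carries a C5 methyl ether and an allyl ether, so the end game needs deallylation, acetylation and a chelation-controlled demethylation beside the acetate.
- **Comparison.** Both plans form C2–C3. The alternative does so intermolecularly with reagent control of two centres; the chosen plan does so intramolecularly with catalyst control of one centre and substrate control of the second. The chosen plan's redesigned protecting groups give the gentler end game.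

Key step: step 4

**Remarks on the chemistry (assumptions).**
- The sense of induction of Rh2(PTTL)4 in a 1,6-insertion of this kind cannot be deduced safely by analogy. The route is written for whichever ligand enantiomer proves to deliver (2S)-6.
- C2 keeps one spatial arrangement from 6 to 11. Its descriptor changes from S (6, 7) to R (8–11) only because C3 outranks ring B once it carries oxygen.
- Compounds 1 and 2 are taken as catalogue reagents.

## Route

Step 1
Reactants: 1 1-(2,6-dihydroxy-4-methoxyphenyl)ethanone; 2 1,2-bis(benzyloxy)-4-(chloromethyl)benzene (2.2 equiv)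
Product: 3 1-(2,6-bis{[3,4-bis(benzyloxy)benzyl]oxy}-4-methoxyphenyl)ethanone
Conditions: K2CO3, KI (cat.), DMF, 60 °C
Reagents that add atoms: none
Why: Double Williamson ether synthesis (SN2) of the two phenoxides in a dipolar aprotic solvent; in-situ iodide exchange (Finkelstein) helps the second, hydrogen-bonded hydroxyl to react, and the acetyl group lowers the ring nucleophilicity enough to keep C-benzylation minor.

Step 2
Reactants: 3 1-(2,6-bis{[3,4-bis(benzyloxy)benzyl]oxy}-4-methoxyphenyl)ethanone
Product: 4 1-(2,6-bis{[3,4-bis(benzyloxy)benzyl]oxy}-4-methoxyphenyl)-4,4,4-trifluorobutane-1,3-dione (used crude)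
Conditions: LiN(SiMe3)2, THF, −78 °C; CF3CO2CH2CF3, −78 °C; cold 1 M HCl work-up
Reagents that add atoms: 2,2,2-trifluoroethyl trifluoroacetate, O=C(OCC(F)(F)F)C(F)(F)F
Why: Crossed Claisen acylation of the kinetic lithium enolate of the methyl ketone by an activated trifluoroacetate; the 1,3-diketone is needed because a simple aryl methyl ketone does not accept a diazo group, and the benzylic ether hydrogens are far too weakly acidic to interfere.

Step 3
Reactants: 4 1-(2,6-bis{[3,4-bis(benzyloxy)benzyl]oxy}-4-methoxyphenyl)-4,4,4-trifluorobutane-1,3-dione
Product: 5 1-(2,6-bis{[3,4-bis(benzyloxy)benzyl]oxy}-4-methoxyphenyl)-2-diazoethanone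
Conditions: 4-acetamidobenzenesulfonyl azide, Et3N, H2O (1 equiv), MeCN, rt
Reagents that add atoms: 4-acetamidobenzenesulfonyl azide, CC(=O)Nc1ccc(cc1)S(=O)(=O)N=[N+]=[N-]
Why: Deacylative Regitz diazo transfer: the enolised diketone adds to the sulfonyl azide and the adduct fragments with transfer of the trifluoroacetyl group to the sulfonamide nitrogen, leaving the diazomethyl ketone; amine base at room temperature leaves all ethers untouched, and the acetamido-substituted azide is among the safer transfer reagents.

Step 4
Reactants: 5 1-(2,6-bis{[3,4-bis(benzyloxy)benzyl]oxy}-4-methoxyphenyl)-2-diazoethanone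
Product: 6 (2S)-2-[3,4-bis(benzyloxy)phenyl]-5-{[3,4-bis(benzyloxy)benzyl]oxy}-7-methoxychroman-4-one
Conditions: Rh2(PTTL)4 (2 mol %; the antipode that gives (2S)-6), 4 Å molecular sieves, CH2Cl2, 0 °C, slow addition of 5
Reagents that add atoms: none
Why: Dirhodium tetrakis(N-phthaloyl-tert-leucinate) displaces N2 from 5 to give an electrophilic acyl carbenoid at C3, which takes a benzylic ether hydrogen of one arylmethoxy arm through a concerted, asynchronous three-centre transition state with hydride-transfer character and forms C2–C3 as the metal departs. The closest known reaction type is the chiral dirhodium carboxylate-catalysed insertion of ortho-alkoxyaryl diazo ketones into the C–H bond next to the ether oxygen, which gives 2-substituted chroman-4-ones. Ring C closes in a 1,6 mode through a six-membered array, because position 5 of the chain C3–C4–C4a–C8a–O1–C2 is the oxygen atom and the only activated C–H lies one atom further. C2 is set by the catalyst: the phthalimido walls of the carboxylate ligands decide which of the two enantiotopic benzylic hydrogens is replaced. The step needs chemoselectivity for insertion over attack of an ether lone pair, which would give a five-membered oxonium ylide and then a 1,2-shift of the arylmethyl group. In its favour, the C–H bond is doubly activated by O1 and the para-benzyloxy group, an aryl ether oxygen is a weak donor, the two ortho substituents twist the acyl group out of the ring plane (a geometry the planar five-membered ylide tolerates less well than the six-membered insertion array), and a carboxylate catalyst of moderate electrophilicity in a non-coordinating solvent is used in place of a perfluorinated one. Site selectivity is not an issue because the two arms are homotopic and both lead to 6, while the remote OCH2Ph hydrogens would need a ring of eleven or more members; slow addition keeps carbene dimerisation down.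

Step 5
Reactants: 6 (2S)-2-[3,4-bis(benzyloxy)phenyl]-5-{[3,4-bis(benzyloxy)benzyl]oxy}-7-methoxychroman-4-one
Product: 7 {[(2S)-2-[3,4-bis(benzyloxy)phenyl]-5-{[3,4-bis(benzyloxy)benzyl]oxy}-7-methoxy-2H-chromen-4-yl]oxy}trimethylsilane (used crude)
Conditions: Me3SiOTf, Et3N, CH2Cl2, −20 → 0 °C; cold NaHCO3 wash
Reagents that add atoms: trimethylsilyl trifluoromethanesulfonate, C[Si](C)(C)OS(=O)(=O)C(F)(F)F
Why: Soft enolisation: the silyl triflate silylates the C4 carbonyl oxygen and the amine removes a C3 proton, so no free enolate is formed and the E1cB opening of ring C that would erase C2 has no alkoxide to start from; excess amine buffers the Lewis acid, and C2 is not touched.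

Step 6
Reactants: 7 {[(2S)-2-[3,4-bis(benzyloxy)phenyl]-5-{[3,4-bis(benzyloxy)benzyl]oxy}-7-methoxy-2H-chromen-4-yl]oxy}trimethylsilane
Product: 9 (2R,3R)-2-[3,4-bis(benzyloxy)phenyl]-5-{[3,4-bis(benzyloxy)benzyl]oxy}-3-hydroxy-7-methoxychroman-4-one, via 3,4-epoxy-4-silyloxyflavan 8 (not isolated)
Conditions: dimethyldioxirane (acetone solution), CH2Cl2, −40 → 0 °C; then 0.5 M HCl, THF, 0 °C
Reagents that add atoms: dimethyldioxirane, CC1(C)OO1
Why: Rubottom oxidation: the neutral dioxirane epoxidises the electron-rich C3=C4 bond from the face opposite the C2 aryl group, and dilute acid opens the silyloxy oxirane at C4 with loss of the silyl group, so the C3–O bond is never broken and the hydroxyl ends trans to the aryl group (3R); the trans isomer, with both substituents equatorial, is also the thermodynamically preferred one.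

Step 7
Reactants: 9 (2R,3R)-2-[3,4-bis(benzyloxy)phenyl]-5-{[3,4-bis(benzyloxy)benzyl]oxy}-3-hydroxy-7-methoxychroman-4-one
Product: 10 (2R,3R)-2-[3,4-bis(benzyloxy)phenyl]-5-{[3,4-bis(benzyloxy)benzyl]oxy}-7-methoxy-4-oxochroman-3-yl acetate
Conditions: Ac2O, pyridine, DMAP (cat.), CH2Cl2, 0 °C → rt
Reagents that add atoms: acetic anhydride, CC(=O)OC(C)=O
Why: Nucleophile-catalysed O-acylation of the only free hydroxyl; the mild amine base at or below room temperature should neither epimerise C3 nor open ring C.

Step 8
Reactants: 10 (2R,3R)-2-[3,4-bis(benzyloxy)phenyl]-5-{[3,4-bis(benzyloxy)benzyl]oxy}-7-methoxy-4-oxochroman-3-yl acetate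
Product: 11 3-O-acetylpadmatin, (2R,3R)-2-(3,4-dihydroxyphenyl)-5-hydroxy-7-methoxy-4-oxochroman-3-yl acetate
Conditions: H2 (1 atm), Pd/C, EtOAc–MeOH, rt
Reagents that add atoms: none
Why: Heterogeneous hydrogenolysis of all five benzylic aryl ether C–O bonds over palladium on carbon under neutral conditions; the acetate, the aryl methyl ether and the hydrogen-bonded aryl ketone are inert at one atmosphere, and the hindered, cyclic C2–O1 bond should react much more slowly than the open OCH2Ar groups, so the reaction is stopped once debenzylation is complete.

## Compound list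

1 | 1-(2,6-dihydroxy-4-methoxyphenyl)ethanone | CC(=O)c1c(O)cc(OC)cc1O | starting material
2 | 1,2-bis(benzyloxy)-4-(chloromethyl)benzene | ClCc1ccc(OCc2ccccc2)c(OCc2ccccc2)c1 | starting material
3 | 1-(2,6-bis{[3,4-bis(benzyloxy)benzyl]oxy}-4-methoxyphenyl)ethanone | CC(=O)c1c(OCc2ccc(OCc3ccccc3)c(OCc3ccccc3)c2)cc(OC)cc1OCc1ccc(OCc2ccccc2)c(OCc2ccccc2)c1 | intermediate
4 | 1-(2,6-bis{[3,4-bis(benzyloxy)benzyl]oxy}-4-methoxyphenyl)-4,4,4-trifluorobutane-1,3-dione | O=C(CC(=O)C(F)(F)F)c1c(OCc2ccc(OCc3ccccc3)c(OCc3ccccc3)c2)cc(OC)cc1OCc1ccc(OCc2ccccc2)c(OCc2ccccc2)c1 | intermediate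
5 | 1-(2,6-bis{[3,4-bis(benzyloxy)benzyl]oxy}-4-methoxyphenyl)-2-diazoethanone | [N-]=[N+]=CC(=O)c1c(OCc2ccc(OCc3ccccc3)c(OCc3ccccc3)c2)cc(OC)cc1OCc1ccc(OCc2ccccc2)c(OCc2ccccc2)c1 | intermediate
6 | (2S)-2-[3,4-bis(benzyloxy)phenyl]-5-{[3,4-bis(benzyloxy)benzyl]oxy}-7-methoxychroman-4-one | COc1cc(OCc3ccc(OCc4ccccc4)c(OCc4ccccc4)c3)c2c(c1)O[C@H](c1ccc(OCc3ccccc3)c(OCc3ccccc3)c1)CC2=O | intermediate
7 | {[(2S)-2-[3,4-bis(benzyloxy)phenyl]-5-{[3,4-bis(benzyloxy)benzyl]oxy}-7-methoxy-2H-chromen-4-yl]oxy}trimethylsilane | COc1cc(OCc3ccc(OCc4ccccc4)c(OCc4ccccc4)c3)c2c(c1)O[C@H](c1ccc(OCc3ccccc3)c(OCc3ccccc3)c1)C=C2O[Si](C)(C)C | intermediate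
8 | 3,4-epoxide of 7 with the oxirane oxygen anti to the C2 aryl group, (1aR,2R,7bR)-2-[3,4-bis(benzyloxy)phenyl]-7-{[3,4-bis(benzyloxy)benzyl]oxy}-5-methoxy-7b-[(trimethylsilyl)oxy]-1a,7b-dihydro-2H-oxireno[2,3-c]chromene | COc1cc(OCc3ccc(OCc4ccccc4)c(OCc4ccccc4)c3)c2c(c1)O[C@H](c1ccc(OCc3ccccc3)c(OCc3ccccc3)c1)[C@H]5O[C@@]25O[Si](C)(C)C | intermediate
9 | (2R,3R)-2-[3,4-bis(benzyloxy)phenyl]-5-{[3,4-bis(benzyloxy)benzyl]oxy}-3-hydroxy-7-methoxychroman-4-one | COc1cc(OCc3ccc(OCc4ccccc4)c(OCc4ccccc4)c3)c2c(c1)O[C@H](c1ccc(OCc3ccccc3)c(OCc3ccccc3)c1)[C@@H](O)C2=O | intermediate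
10 | (2R,3R)-2-[3,4-bis(benzyloxy)phenyl]-5-{[3,4-bis(benzyloxy)benzyl]oxy}-7-methoxy-4-oxochroman-3-yl acetate | COc1cc(OCc3ccc(OCc4ccccc4)c(OCc4ccccc4)c3)c2c(c1)O[C@H](c1ccc(OCc3ccccc3)c(OCc3ccccc3)c1)[C@@H](OC(C)=O)C2=O | intermediate
11 | 3-O-acetylpadmatin, (2R,3R)-2-(3,4-dihydroxyphenyl)-5-hydroxy-7-methoxy-4-oxochroman-3-yl acetate | COc1cc(O)c2c(c1)O[C@H](c1ccc(O)c(O)c1)[C@@H](OC(C)=O)C2=O | target

## Step count and least certain steps

Total step count: 8. Longest linear sequence: 8 steps (1 → 11; the route is linear, with 2 entering in step 1).

**Step 4 (key step).**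
- What may go wrong: capture of the carbenoid by an ether lone pair followed by 1,2-shift of the arylmethyl group, or weak discrimination between the two enantiotopic benzylic hydrogens. The electron-rich aryl group that makes the C–H bond hydridic also stabilises the migrating group, and a terminal acyl carbenoid is less selective than a donor-substituted one.
- Fallback (sets out from 1 and 2, rejoins at 6): the C2–aryl bond is made in place of C2–C3, by conjugate arylation of a chromone.
  - Alkylation of 1 with one equivalent of 2 (K2CO3, acetone, reflux; the second hydroxyl is shielded by its hydrogen bond) should give 1-(2-{[3,4-bis(benzyloxy)benzyl]oxy}-6-hydroxy-4-methoxyphenyl)ethanone F1.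
  - Condensation with Me2NCH(OMe)2 at 90 °C gives the enaminone (E)-1-(2-{[3,4-bis(benzyloxy)benzyl]oxy}-6-hydroxy-4-methoxyphenyl)-3-(dimethylamino)prop-2-en-1-one F2.
  - Warming F2 in acetic acid closes it to 5-{[3,4-bis(benzyloxy)benzyl]oxy}-7-methoxy-4H-chromen-4-one F3.
  - Rhodium-catalysed enantioselective 1,4-addition of [3,4-bis(benzyloxy)phenyl]boronic acid F4 ([Rh(OH)(cod)]2 with a chiral biaryl bisphosphine, aqueous dioxane; ligand enantiomer chosen for 2S) gives 6.

**Step 5.**
- What may go wrong: partial loss of configuration at C2 by reversible cleavage of the C2–O1 bond while the carbonyl is silylated (a cation at C2 is stabilised by the para-benzyloxy group), or hydrolytic reversion of the enol ether on work-up.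
- Fallback (sets out from 6, rejoins at 9): no silyl enol ether and no Lewis acid are used. The lithium enolate is formed with LiN(SiMe3)2 in THF at −78 °C, where ring opening is slow, and hydroxylated directly with 3-phenyl-2-(phenylsulfonyl)oxaziridine from the face opposite the aryl group, then quenched cold with acid.

**Step 6.**
- What may go wrong: insufficient facial selectivity in the oxygen transfer, or loss of the enol ether by hydrolysis or further oxidation before the epoxide is formed.
- Fallback (sets out from 7, rejoins at 9): dihydroxylation of the enol ether with OsO4 (cat.) and N-methylmorpholine N-oxide in aqueous acetone at 0 °C. The bulkier oxidant adds by cycloaddition on the face away from the aryl group, and the resulting silyloxy diol collapses to 9 under buffered conditions.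

**Step 8.**
- What may go wrong: hydrogenolytic opening of ring C at the benzylic C2–O1 bond on prolonged exposure, or slow cleavage of the electron-rich O5 arylmethyl ether.
- Fallback (sets out from 10, rejoins at 11): Lewis-acid cleavage in place of reduction, with BCl3 and pentamethylbenzene as cation scavenger in CH2Cl2 at −78 °C. The chelated O5 ether and the four benzyl ethers ionise readily, while the acetate and the unchelated O7 methyl ether should remain.

## Further compounds

F1 | step 4 | 1-(2-{[3,4-bis(benzyloxy)benzyl]oxy}-6-hydroxy-4-methoxyphenyl)ethanone | CC(=O)c1c(O)cc(OC)cc1OCc1ccc(OCc2ccccc2)c(OCc2ccccc2)c1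
F2 | step 4 | (E)-1-(2-{[3,4-bis(benzyloxy)benzyl]oxy}-6-hydroxy-4-methoxyphenyl)-3-(dimethylamino)prop-2-en-1-one | CN(C)/C=C/C(=O)c1c(O)cc(OC)cc1OCc1ccc(OCc2ccccc2)c(OCc2ccccc2)c1
F3 | step 4 | 5-{[3,4-bis(benzyloxy)benzyl]oxy}-7-methoxy-4H-chromen-4-one | COc1cc(OCc3ccc(OCc4ccccc4)c(OCc4ccccc4)c3)c2c(c1)occc2=O
F4 | step 4 | [3,4-bis(benzyloxy)phenyl]boronic acid | OB(O)c1ccc(OCc2ccccc2)c(OCc2ccccc2)c1
F0 | step 5 | none | none
F0 | step 6 | none | none
F0 | step 8 | none | none
A1 | alternative 1 | 3',4'-di-O-benzyl-3-O-acetylpadmatin, (2R,3R)-2-[3,4-bis(benzyloxy)phenyl]-5-hydroxy-7-methoxy-4-oxochroman-3-yl acetate | COc1cc(O)c2c(c1)O[C@H](c1ccc(OCc3ccccc3)c(OCc3ccccc3)c1)[C@@H](OC(C)=O)C2=O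
A2 | alternative 1 | (2R,3R)-2-[3,4-bis(benzyloxy)phenyl]-4-oxo-5-(phenylsulfinyl)-3,4-dihydro-2H-pyran-3-yl acetate (sulfur configuration immaterial) | O=C1C(S(=O)c2ccccc2)=CO[C@H](c2ccc(OCc3ccccc3)c(OCc3ccccc3)c2)[C@H]1OC(C)=O
A3 | alternative 1 | 1,3-dimethoxy-1-(trimethylsilyloxy)buta-1,3-diene (ketene acetal geometry immaterial) | C=C(OC)C=C(OC)O[Si](C)(C)C
A4 | alternative 2 | 5-(benzyloxy)-2-[3,4-bis(benzyloxy)phenyl]-7-methoxy-4H-chromen-4-one | COc1cc(OCc2ccccc2)c2c(c1)oc(-c1ccc(OCc3ccccc3)c(OCc3ccccc3)c1)cc2=O
A5 | alternative 2 | 3-(benzyloxy)-2-iodo-5-methoxyphenol | COc1cc(O)c(I)c(OCc2ccccc2)c1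
A6 | alternative 2 | 1,2-bis(benzyloxy)-4-ethynylbenzene | C#Cc1ccc(OCc2ccccc2)c(OCc2ccccc2)c1
A7 | alternative 3 | 3-O-allyl-3',4'-di-O-benzyl-5-O-methylpadmatin, (2R,3R)-3-(allyloxy)-2-[3,4-bis(benzyloxy)phenyl]-5,7-dimethoxychroman-4-one | COc1cc(OC)c2c(c1)O[C@H](c1ccc(OCc3ccccc3)c(OCc3ccccc3)c1)[C@@H](OCC=C)C2=O
A8 | alternative 3 | (2R,3R)-2-(allyloxy)-3-[3,4-bis(benzyloxy)phenyl]-1-(2-fluoro-4,6-dimethoxyphenyl)-3-hydroxypropan-1-one | COc1cc(OC)c(c(F)c1)C(=O)[C@H](OCC=C)[C@H](O)c1ccc(OCc2ccccc2)c(OCc2ccccc2)c1
A9 | alternative 3 | 2-(allyloxy)-1-(2-fluoro-4,6-dimethoxyphenyl)ethanone | COc1cc(OC)c(c(F)c1)C(=O)COCC=C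
A10 | alternative 3 | 3,4-bis(benzyloxy)benzaldehyde | O=Cc1ccc(OCc2ccccc2)c(OCc2ccccc2)c1
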